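Uprolide D is disconnected at the C4–O bond of the tetrahydrofuran (O, C4, C5, C6, C7) that bridges the 14-membered carbocycle beside the C3 carbinol. In one operation, acid-promoted transannular attack of the C7 hydroxyl on C4 of a (3R,4R)-epoxide closes this ring, inverts C4 and releases the C3 hydroxyl. The precursor is a 13-O-silyl cembranolide carrying the E-derived 3,4-epoxide, the (7R)-allylic alcohol and the cis-fused α-methylene lactone. It is assembled from two alkynols by an indium-mediated allylation–lactonisation, Ni/Cr macrocyclisation at C7–C8, CBS correction of C7 and Shi epoxidation.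

Key step: step 21

Remark: cembrane numbering (C1–C20) is used for all intermediates; the ring-closing Ni/Cr coupling is not assumed to control C7, so C7 is set afterwards by reagent control, and O13 stays silylated so that only the C7 hydroxyl can reach the epoxide.

Step 1
Reactants: 1 hex-5-yn-1-ol
Product: 2 5-iodohex-5-en-1-ol
Conditions: NaI, Me3SiCl, H2O (0.5 equiv), MeCN, rt
Reagents that add atoms: sodium iodide, [Na+].[I-]
Why: HI generated in situ adds across the terminal alkyne in the Markovnikov sense (alkyne hydroiodination), placing iodine on the internal carbon that becomes C8 and leaving the primary alcohol untouched.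

Step 2
Reactants: 2 5-iodohex-5-en-1-ol
Product: 3 5-iodohex-5-enal
Conditions: Dess–Martin periodinane, CH2Cl2, 0 °C to rt
Reagents that add atoms: none
Why: Dess–Martin oxidation converts the primary alcohol into the aldehyde (future C12) under neutral conditions that spare the vinyl iodide.

Step 3
Reactants: 3 5-iodohex-5-enal
Product: 4 methyl (2Z)-7-iodoocta-2,7-dienoate
Conditions: methyl bis(2,2,2-trifluoroethyl)phosphonoacetate, KN(SiMe3)2, 18-crown-6, THF, −78 °C
Reagents that add atoms: methyl 2-[bis(2,2,2-trifluoroethoxy)phosphoryl]acetate, COC(=O)CP(=O)(OCC(F)(F)F)OCC(F)(F)F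
Why: The Still–Gennari variant of the Horner–Wadsworth–Emmons olefination collapses under kinetic control to the Z-enoate, giving the cis C12=C13 geometry that a cis-epoxide requires.

Step 4
Reactants: 4 methyl (2Z)-7-iodoocta-2,7-dienoate
Product: 5 (2Z)-7-iodoocta-2,7-dien-1-ol
Conditions: iBu2AlH (2.2 equiv), CH2Cl2, −78 °C; aq. KNaC4H4O6
Reagents that add atoms: none
Why: iBu2AlH reduces the conjugated ester by 1,2-hydride addition to the allylic alcohol without changing the alkene geometry or touching the vinyl iodide.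

Step 5
Reactants: 5 (2Z)-7-iodoocta-2,7-dien-1-ol
Product: 6 [(2S,3R)-3-(4-iodopent-4-en-1-yl)oxiran-2-yl]methanol
Conditions: Ti(OiPr)4 (10 mol%), L-(+)-diethyl tartrate (12 mol%), t-BuOOH, 4 Å sieves, CH2Cl2, −20 °C
Reagents that add atoms: tert-butyl hydroperoxide, CC(C)(C)OO
Why: In this Sharpless asymmetric epoxidation the titanium tartrate complex binds the allylic alcohol and the L-(+)-tartrate directs oxygen to the face that gives the (2S,3R)-cis-epoxide, which fixes C13 and ignores the non-allylic iodoalkene.

Step 6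
Reactants: 6 [(2S,3R)-3-(4-iodopent-4-en-1-yl)oxiran-2-yl]methanol
Product: 7 (2R,3S)-7-iodo-3-methyloct-7-ene-1,2-diol
Conditions: Me3Al (3 equiv), hexane/CH2Cl2, 0 °C to rt
Reagents that add atoms: trimethylaluminium (Me3Al), C[Al](C)C
Why: The aluminium alkoxide of the epoxy alcohol directs methyl transfer to the distal epoxide carbon with SN2 inversion (hydroxyl-directed regioselective epoxide opening), so the cis-epoxide gives the syn 3-methyl-1,2-diol with C12 set as S and C13 retained.

Step 7
Reactants: 7 (2R,3S)-7-iodo-3-methyloct-7-ene-1,2-diol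
Product: 8 (2R,3S)-2-hydroxy-7-iodo-3-methyloct-7-enal
Conditions: TEMPO (2,2,6,6-tetramethylpiperidin-1-oxyl, cat.), N-chlorosuccinimide, Bu4NCl, CH2Cl2/aq. NaHCO3 (pH about 8.6), rt; used crude
Reagents that add atoms: none
Why: Oxoammonium (TEMPO) oxidation with N-chlorosuccinimide as terminal oxidant is selective for the unhindered primary hydroxyl over the secondary one and should give the α-hydroxy aldehyde, which is used at once because it equilibrates with its dimer.

Step 8
Reactants: 9 pent-4-yn-1-ol
Product: 10 tert-butyldimethyl(pent-4-yn-1-yloxy)silane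
Conditions: t-BuMe2SiCl, imidazole, CH2Cl2, rt
Reagents that add atoms: tert-butyldimethylsilyl chloride, CC(C)(C)[Si](C)(C)Cl
Why: Standard silyl ether formation protects the future C7 hydroxyl for the organoaluminium chemistry that follows.

Step 9
Reactants: 10 tert-butyldimethyl(pent-4-yn-1-yloxy)silane
Product: 13 (3E)-7-(tert-butyldimethylsilyloxy)-4-methylhept-3-en-1-ol, via alkenyldimethylalane 11 (not isolated), via lithium alkenylaluminate 12 (not isolated)
Conditions: Me3Al (2.5 equiv), Cp2ZrCl2 (25 mol%), CH2Cl2, 0 °C to rt; n-BuLi, hexane/THF, −78 °C; ethylene oxide, −78 °C to rt; dil. HCl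
Reagents that add atoms: trimethylaluminium (Me3Al), C[Al](C)C; ethylene oxide, C1CO1
Why: Negishi zirconium-catalysed carboalumination adds methyl and aluminium syn across the alkyne with methyl on the internal carbon, and the derived aluminate opens ethylene oxide with retention at the alkenyl carbon, so the E-trisubstituted C3=C4 alkene is fixed by the mechanism.

Step 10
Reactants: 13 (3E)-7-(tert-butyldimethylsilyloxy)-4-methylhept-3-en-1-ol
Product: 14 (3E)-7-(tert-butyldimethylsilyloxy)-4-methylhept-3-enal
Conditions: Dess–Martin periodinane, NaHCO3, CH2Cl2, 0 °C; used at once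
Reagents that add atoms: none
Why: Buffered Dess–Martin oxidation gives the β,γ-unsaturated aldehyde without the acid or base that would move the alkene into conjugation.

Step 11
Reactants: 14 (3E)-7-(tert-butyldimethylsilyloxy)-4-methylhept-3-enal
Product: 15 methyl (5E)-9-(tert-butyldimethylsilyloxy)-3-hydroxy-6-methyl-2-methylidenenon-5-enoate (racemic at the carbinol carbon)
Conditions: iBu2AlH, N-methylmorpholine N-oxide, THF, 0 °C; methyl propiolate, 0 °C; then 14, 0 °C to rt; aq. KNaC4H4O6
Reagents that add atoms: methyl propiolate, C#CC(=O)OC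
Why: Hydroalumination of methyl propiolate gives an α-aluminoacrylate that adds to the aldehyde (vinylalumination, a non-basic route to Morita–Baylis–Hillman adducts), and the new carbinol centre is formed as a racemate that step 12 erases.

Step 12
Reactants: 15 methyl (5E)-9-(tert-butyldimethylsilyloxy)-3-hydroxy-6-methyl-2-methylidenenon-5-enoate
Product: 16 methyl (2Z,5E)-2-(bromomethyl)-9-(tert-butyldimethylsilyloxy)-6-methylnona-2,5-dienoate
Conditions: N-bromosuccinimide, Me2S, CH2Cl2, 0 °C to rt
Reagents that add atoms: N-bromosuccinimide, O=C1CCC(=O)N1Br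
Why: Corey–Kim-type activation of the allylic alcohol as its oxysulfonium salt followed by SN2' attack of bromide moves the alkene into conjugation with the ester and gives the thermodynamically favoured (2Z)-2-(bromomethyl)enoate.

Step 13
Reactants: 8 (2R,3S)-2-hydroxy-7-iodo-3-methyloct-7-enal; 16 methyl (2Z,5E)-2-(bromomethyl)-9-(tert-butyldimethylsilyloxy)-6-methylnona-2,5-dienoate
Product: 18 (4S,5R)-5-[(1R,2S)-1-hydroxy-6-iodo-2-methylhept-6-en-1-yl]-3-methylidene-4-[(2E)-6-(tert-butyldimethylsilyloxy)-3-methylhex-2-en-1-yl]oxolan-2-one, via open-chain hydroxy ester 17 (not isolated)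
Conditions: In powder, THF/H2O (1:1), rt; then PPTS (pyridinium p-toluenesulfonate, cat.), benzene, 50 °C
Reagents that add atoms: none
Why: In this indium-mediated Barbier allylation followed by acid-catalysed γ-lactonisation, the Z-configured allylindium reacts through its γ-carbon (C1) in a chair transition state that places the C14 hydroxyl and the C1 side chain syn (cis-lactone), while chelation of indium by the free C13 hydroxyl and the aldehyde oxygen directs attack anti to the C12-bearing chain, so C14 (R) and C1 (S) are set relative to C13 as the syn,syn triad and the five-membered lactone through O14 should form in preference to the six-membered one through O13.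

Step 14
Reactants: 18 the hydroxy lactone from step 13
Product: 19 (4S,5R)-5-[(1R,2S)-1-(tert-butyldimethylsilyloxy)-6-iodo-2-methylhept-6-en-1-yl]-3-methylidene-4-[(2E)-6-(tert-butyldimethylsilyloxy)-3-methylhex-2-en-1-yl]oxolan-2-one
Conditions: t-BuMe2SiOTf, 2,6-lutidine, CH2Cl2, −78 to 0 °C
Reagents that add atoms: tert-butyldimethylsilyl triflate, CC(C)(C)[Si](C)(C)OS(=O)(=O)C(F)(F)F
Why: The silyl triflate with a hindered base silylates the hindered secondary C13 hydroxyl, masking the only other hydroxyl that could later reach the epoxide.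

Step 15
Reactants: 19 the bis-silyl ether from step 14
Product: 20 (4S,5R)-5-[(1R,2S)-1-(tert-butyldimethylsilyloxy)-6-iodo-2-methylhept-6-en-1-yl]-4-[(2E)-6-hydroxy-3-methylhex-2-en-1-yl]-3-methylideneoxolan-2-one
Conditions: HF·pyridine, pyridine, THF, 0 °C
Reagents that add atoms: none
Why: Buffered HF·pyridine cleaves the unhindered primary silyl ether much faster than the hindered secondary one (selective desilylation).

Step 16
Reactants: 20 the primary alcohol from step 15
Product: 21 (4E)-6-[(3S,4R... cembrane C1,C14)-lactone]-aldehyde, that is (4E)-6-{(2R,3S)-2-[(1R,2S)-1-(tert-butyldimethylsilyloxy)-6-iodo-2-methylhept-6-en-1-yl]-4-methylidene-5-oxooxolan-3-yl}-4-methylhex-4-enal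
Conditions: Dess–Martin periodinane, CH2Cl2, 0 °C to rt
Reagents that add atoms: none
Why: Dess–Martin oxidation gives the C7 aldehyde without epimerising the lactone or touching the acrylate, the alkenes and the vinyl iodide.

Step 17
Reactants: 21 the seco iodo aldehyde from step 16
Product: 22 (1S,3E,12S,13R,14R)-13-(tert-butyldimethylsilyloxy)-7-hydroxycembra-3,8(19),15(17)-trien-16,14-olide as a mixture of C7 epimers
Conditions: CrCl2 (10 equiv), NiCl2 (1 mol% of the CrCl2), DMSO/THF, rt, slow addition to about 0.003 M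
Reagents that add atoms: none
Why: In this Nozaki–Hiyama–Kishi reaction, NiCl2-catalysed activation of the C8–I bond, transmetalation to trivalent chromium and chemoselective addition of the alkenylchromium to the aldehyde under high dilution close the 14-membered ring at C7–C8 and install the C8 exo-methylene directly; C7 forms without reliable control and is therefore reset in steps 18 and 19.

Step 18
Reactants: 22 the macrocyclic allylic alcohols from step 17
Product: 23 (1S,3E,12S,13R,14R)-13-(tert-butyldimethylsilyloxy)-7-oxocembra-3,8(19),15(17)-trien-16,14-olide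
Conditions: Dess–Martin periodinane, CH2Cl2, 0 °C
Reagents that add atoms: none
Why: Dess–Martin oxidation of the allylic alcohol converges both C7 epimers on one cross-conjugated enone.

Step 19
Reactants: 23 the macrocyclic enone from step 18
Product: 24 (1S,3E,7R,12S,13R,14R)-13-(tert-butyldimethylsilyloxy)-7-hydroxycembra-3,8(19),15(17)-trien-16,14-olide
Conditions: (S)-2-methyl-CBS-oxazaborolidine (0.5 equiv), catecholborane, toluene, −78 °C
Reagents that add atoms: none
Why: In this Corey–Bakshi–Shibata reduction the (S)-oxazaborolidine binds the ketone with the α-branched alkenyl carbon C8 as the large group and delivers hydride to the face that gives the 7R alcohol by reagent control, and the low temperature should suppress 1,4-reduction and attack on the lactone.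

Step 20
Reactants: 24 the (7R)-allylic alcohol from step 19
Product: 25 (1S,3R,4R,7R,12S,13R,14R)-13-(tert-butyldimethylsilyloxy)-3,4-epoxy-7-hydroxycembra-8(19),15(17)-dien-16,14-olide
Conditions: Shi ketone (D-fructose-derived 1,2:4,5-di-O-isopropylidene-β-D-erythro-2,3-hexodiulo-2,6-pyranose, 30 mol%), KHSO5 (as Oxone), K2CO3, Bu4NHSO4, aq. Na2B4O7 buffer, MeCN/dimethoxymethane, 0 °C
Reagents that add atoms: potassium peroxymonosulfate (KHSO5), [K+].[O-]S(=O)(=O)OO
Why: In this Shi epoxidation the dioxirane from the D-fructose-derived ketone reacts through a spiro transition state with the electron-rich E-trisubstituted C3=C4 alkene, should give the (3R,4R)-epoxide by reagent control, and leaves the 1,1-disubstituted C8=C19 alkene and the electron-poor acrylate alone.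

Step 21
Reactants: 25 the 13-O-silyl 3,4-epoxy-7-hydroxy cembranolide from step 20
Product: 26 13-O-(tert-butyldimethylsilyl)uprolide D
Conditions: PPTS (10 mol%), CH2Cl2, 0 °C to rt
Reagents that add atoms: none
Why: PPTS protonates the epoxide oxygen, the tertiary C4–O bond lengthens, and the C7 hydroxyl held across the ring attacks C4 from the side opposite the leaving oxygen, after which proton loss gives the ether and the C3 hydroxyl. The closest known reaction type is the acid-catalysed cyclisation of 4,5-epoxy alcohols to 2-(1-hydroxyalkyl)tetrahydrofurans, used in polyether synthesis and in transannular cases in macrocyclic terpenoids. The one new ring, the tetrahydrofuran O–C4–C5–C6–C7, closes in the 5-exo-tet mode across the 14-membered ring. C4 is the stereocentre made here: backside attack inverts it (R to S), so it is dictated by the (3R,4R)-epoxide from step 20, while C3 keeps its configuration and the 7R carbinol places the two ring bonds of the ether cis. The step needs attack at C4 and not C3, and by O7 and no other nucleophile; the tertiary, cation-stabilising C4 and the five-membered exo closure (against a 6-endo tetrahydropyran) secure the first, and silylation of O13, which could otherwise reach C3 in a 6-exo mode, together with a non-nucleophilic counter-ion secures the second.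

Step 22
Reactants: 26 13-O-(tert-butyldimethylsilyl)uprolide D
Product: 27 uprolide D
Conditions: HF·pyridine, THF, 0 °C to rt
Reagents that add atoms: none
Why: Fluoride cleavage of the secondary silyl ether under mildly acidic conditions (desilylation) frees O13 without opening the lactone, adding to the acrylate or disturbing the ether bridge.

Compound list
1 | hex-5-yn-1-ol | C#CCCCCO | starting material
2 | 5-iodohex-5-en-1-ol | C=C(I)CCCCO | intermediate
3 | 5-iodohex-5-enal | C=C(I)CCCC=O | intermediate
4 | methyl (2Z)-7-iodoocta-2,7-dienoate | C=C(I)CCC/C=C\C(=O)OC | intermediate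
5 | (2Z)-7-iodoocta-2,7-dien-1-ol | C=C(I)CCC/C=C\CO | intermediate
6 | [(2S,3R)-3-(4-iodopent-4-en-1-yl)oxiran-2-yl]methanol | C=C(I)CCC[C@H]1O[C@H]1CO | intermediate
7 | (2R,3S)-7-iodo-3-methyloct-7-ene-1,2-diol | C=C(I)CCC[C@H](C)[C@@H](O)CO | intermediate
8 | (2R,3S)-2-hydroxy-7-iodo-3-methyloct-7-enal | C=C(I)CCC[C@H](C)[C@@H](O)C=O | intermediate
9 | pent-4-yn-1-ol | C#CCCCO | starting material
10 | tert-butyldimethyl(pent-4-yn-1-yloxy)silane | C#CCCCO[Si](C)(C)C(C)(C)C | intermediate
11 | dimethyl[(1E)-5-(tert-butyldimethylsilyloxy)-2-methylpent-1-en-1-yl]alumane | C[Al](C)/C=C(\C)CCCO[Si](C)(C)C(C)(C)C | intermediate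
12 | lithium butyl(dimethyl)[(1E)-5-(tert-butyldimethylsilyloxy)-2-methylpent-1-en-1-yl]aluminate | [Li+].CCCC[Al-](C)(C)/C=C(\C)CCCO[Si](C)(C)C(C)(C)C | intermediate
13 | (3E)-7-(tert-butyldimethylsilyloxy)-4-methylhept-3-en-1-ol | OCC/C=C(\C)CCCO[Si](C)(C)C(C)(C)C | intermediate
14 | (3E)-7-(tert-butyldimethylsilyloxy)-4-methylhept-3-enal | O=CC/C=C(\C)CCCO[Si](C)(C)C(C)(C)C | intermediate
15 | methyl (5E)-9-(tert-butyldimethylsilyloxy)-3-hydroxy-6-methyl-2-methylidenenon-5-enoate (racemic) | C=C(C(=O)OC)C(O)C/C=C(\C)CCCO[Si](C)(C)C(C)(C)C | intermediate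
16 | methyl (2Z,5E)-2-(bromomethyl)-9-(tert-butyldimethylsilyloxy)-6-methylnona-2,5-dienoate | BrC/C(C(=O)OC)=C\C/C=C(\C)CCCO[Si](C)(C)C(C)(C)C | intermediate
17 | methyl (3S,4R,5R,6S)-4,5-dihydroxy-10-iodo-6-methyl-2-methylidene-3-[(2E)-6-(tert-butyldimethylsilyloxy)-3-methylhex-2-en-1-yl]undec-10-enoate | C=C(I)CCC[C@H](C)[C@@H](O)[C@H](O)[C@@H](C/C=C(\C)CCCO[Si](C)(C)C(C)(C)C)C(=C)C(=O)OC | intermediate
18 | (4S,5R)-5-[(1R,2S)-1-hydroxy-6-iodo-2-methylhept-6-en-1-yl]-3-methylidene-4-[(2E)-6-(tert-butyldimethylsilyloxy)-3-methylhex-2-en-1-yl]oxolan-2-one | C=C(I)CCC[C@H](C)[C@@H](O)[C@@H]1OC(=O)C(=C)[C@@H]1C/C=C(\C)CCCO[Si](C)(C)C(C)(C)C | intermediate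
19 | 13-O-silyl ether of 18 (both hydroxyls as tert-butyldimethylsilyl ethers) | C=C(I)CCC[C@H](C)[C@@H](O[Si](C)(C)C(C)(C)C)[C@@H]1OC(=O)C(=C)[C@@H]1C/C=C(\C)CCCO[Si](C)(C)C(C)(C)C | intermediate
20 | C7 primary alcohol with O13 silylated | C=C(I)CCC[C@H](C)[C@@H](O[Si](C)(C)C(C)(C)C)[C@@H]1OC(=O)C(=C)[C@@H]1C/C=C(\C)CCCO | intermediate
21 | seco C7 aldehyde with C8 vinyl iodide and O13 silylated | C=C(I)CCC[C@H](C)[C@@H](O[Si](C)(C)C(C)(C)C)[C@@H]1OC(=O)C(=C)[C@@H]1C/C=C(\C)CCC=O | intermediate
22 | (1S,3E,12S,13R,14R)-13-(tert-butyldimethylsilyloxy)-7-hydroxycembra-3,8(19),15(17)-trien-16,14-olide, C7 epimers | C=C1CCC[C@H](C)[C@@H](O[Si](C)(C)C(C)(C)C)[C@@H]2OC(=O)C(=C)[C@@H]2C/C=C(\C)CCC1O | intermediate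
23 | (1S,3E,12S,13R,14R)-13-(tert-butyldimethylsilyloxy)-7-oxocembra-3,8(19),15(17)-trien-16,14-olide | C=C1CCC[C@H](C)[C@@H](O[Si](C)(C)C(C)(C)C)[C@@H]2OC(=O)C(=C)[C@@H]2C/C=C(\C)CCC1=O | intermediate
24 | (1S,3E,7R,12S,13R,14R)-13-(tert-butyldimethylsilyloxy)-7-hydroxycembra-3,8(19),15(17)-trien-16,14-olide | C=C1CCC[C@H](C)[C@@H](O[Si](C)(C)C(C)(C)C)[C@@H]2OC(=O)C(=C)[C@@H]2C/C=C(\C)CC[C@H]1O | intermediate
25 | (1S,3R,4R,7R,12S,13R,14R)-13-(tert-butyldimethylsilyloxy)-3,4-epoxy-7-hydroxycembra-8(19),15(17)-dien-16,14-olide | C=C1CCC[C@H](C)[C@@H](O[Si](C)(C)C(C)(C)C)[C@@H]2OC(=O)C(=C)[C@@H]2C[C@H]3O[C@]3(C)CC[C@H]1O | intermediate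
26 | 13-O-(tert-butyldimethylsilyl)uprolide D | C=C1CCC[C@H](C)[C@@H](O[Si](C)(C)C(C)(C)C)[C@@H]2OC(=O)C(=C)[C@@H]2C[C@@H](O)[C@]2(C)CC[C@H]1O2 | intermediate
27 | uprolide D | C=C1CCC[C@H](C)[C@@H](O)[C@@H]2OC(=O)C(=C)[C@@H]2C[C@@H](O)[C@]2(C)CC[C@H]1O2 | target

Total step count: 22. Longest linear sequence: 17 steps (steps 1–7, then 13–22); the second branch (steps 8–12) has 5 steps.

Steps most likely to fail

Step 13. The union may suffer from poor facial selectivity if chelation by the free hydroxyl is incomplete, from erosion of the syn preference through isomerisation of the allylindium, or from loss of aldehyde 8 by oligomerisation before it reacts. The fallback replaces the aqueous Barbier reaction by a chelation-controlled Lewis-acid allylstannane addition. It sets out from diol 7 and bromide 16 and returns at hydroxy ester 17. Diol 7 is condensed with anisaldehyde dimethyl acetal (PPTS) to the p-methoxybenzylidene acetal F1. iBu2AlH opens F1 regioselectively to the secondary p-methoxybenzyl ether with a free primary alcohol F2, and Dess–Martin oxidation gives the α-(p-methoxybenzyloxy) aldehyde F3. Bromide 16 is converted with Bu3SnLi and CuBr·SMe2 into the allylstannane F4. MgBr2·OEt2 chelates the aldehyde and ether oxygens of F3, and F4 adds in a Keck-type SE2' allylation anti to the C12 chain to give the protected syn,syn hydroxy ester F5. DDQ removes the p-methoxybenzyl group to give 17, which lactonises to 18 as in step 13.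

Step 17. Ring closure may lose out to intermolecular coupling, or the alkenylchromium may be protonated before it finds the aldehyde. The fallback closes the same C7–C8 bond by an intramolecular acyl Stille coupling. It sets out from aldehyde 21 and returns at enone 23, bypassing step 18. Pinnick oxidation (NaClO2, NaH2PO4, 2-methylbut-2-ene) gives the carboxylic acid F6. Pd(PPh3)4 with Me3SnSnMe3 and iPr2NEt exchanges the vinyl iodide for the alkenylstannane in the stannyl acid F7. 1-Chloro-N,N,2-trimethylprop-1-en-1-amine converts F7 into the acid chloride F8, which is not isolated and is cyclised under high dilution with Pd2(dba)3 and tri(2-furyl)phosphine to 23.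

Step 20. Facial selectivity may be poor if the ring conformation shields the face that the catalyst prefers, and the allylic alcohol may be over-oxidised during a slow reaction. The fallback moves the epoxidation to the open-chain stage, where reagent control is not opposed by a ring. It sets out from bis-silyl ether 19 and returns at epoxy alcohol 25. Shi epoxidation of 19 under the conditions of step 20 gives the (3R,4R)-epoxide F9. Bu4NF buffered with AcOH removes the primary silyl group to give the epoxy alcohol F10, and Dess–Martin oxidation gives the epoxy aldehyde F11. CrCl2/NiCl2 ring closure as in step 17 gives the macrocyclic epoxy alcohols F12 as C7 epimers, and Dess–Martin oxidation converges them on the epoxy enone F13. CBS reduction as in step 19 then gives 25; any 7R material in F12 that has already closed the ether is 26 itself.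

Further compounds
F1 | step 13 | (4R)-4-[(2S)-6-iodohept-6-en-2-yl]-2-(4-methoxyphenyl)-1,3-dioxolane (acetal epimers) | C=C(I)CCC[C@H](C)[C@@H]1COC(c2ccc(OC)cc2)O1
F2 | step 13 | (2R,3S)-7-iodo-2-[(4-methoxybenzyl)oxy]-3-methyloct-7-en-1-ol | C=C(I)CCC[C@H](C)[C@@H](OCc1ccc(OC)cc1)CO
F3 | step 13 | (2R,3S)-7-iodo-2-[(4-methoxybenzyl)oxy]-3-methyloct-7-enal | C=C(I)CCC[C@H](C)[C@@H](OCc1ccc(OC)cc1)C=O
F4 | step 13 | methyl (2Z,5E)-9-(tert-butyldimethylsilyloxy)-6-methyl-2-[(tributylstannyl)methyl]nona-2,5-dienoate | CCCC[Sn](CCCC)(CCCC)C/C(C(=O)OC)=C\C/C=C(\C)CCCO[Si](C)(C)C(C)(C)C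
F5 | step 13 | 5-O-(4-methoxybenzyl) ether of hydroxy ester 17 | C=C(I)CCC[C@H](C)[C@@H](OCc1ccc(OC)cc1)[C@H](O)[C@@H](C/C=C(\C)CCCO[Si](C)(C)C(C)(C)C)C(=C)C(=O)OC
F6 | step 17 | carboxylic acid from aldehyde 21 | C=C(I)CCC[C@H](C)[C@@H](O[Si](C)(C)C(C)(C)C)[C@@H]1OC(=O)C(=C)[C@@H]1C/C=C(\C)CCC(=O)O
F7 | step 17 | C8 trimethylstannyl analogue of acid F6 | C=C([Sn](C)(C)C)CCC[C@H](C)[C@@H](O[Si](C)(C)C(C)(C)C)[C@@H]1OC(=O)C(=C)[C@@H]1C/C=C(\C)CCC(=O)O
F8 | step 17 | acid chloride of F7 | C=C([Sn](C)(C)C)CCC[C@H](C)[C@@H](O[Si](C)(C)C(C)(C)C)[C@@H]1OC(=O)C(=C)[C@@H]1C/C=C(\C)CCC(=O)Cl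
F9 | step 20 | (3R,4R)-epoxide of bis-silyl ether 19 | C=C(I)CCC[C@H](C)[C@@H](O[Si](C)(C)C(C)(C)C)[C@@H]1OC(=O)C(=C)[C@@H]1C[C@H]2O[C@]2(C)CCCO[Si](C)(C)C(C)(C)C
F10 | step 20 | (3R,4R)-epoxy primary alcohol | C=C(I)CCC[C@H](C)[C@@H](O[Si](C)(C)C(C)(C)C)[C@@H]1OC(=O)C(=C)[C@@H]1C[C@H]2O[C@]2(C)CCCO
F11 | step 20 | (3R,4R)-epoxy aldehyde | C=C(I)CCC[C@H](C)[C@@H](O[Si](C)(C)C(C)(C)C)[C@@H]1OC(=O)C(=C)[C@@H]1C[C@H]2O[C@]2(C)CCC=O
F12 | step 20 | macrocyclic (3R,4R)-epoxy alcohols, C7 epimers | C=C1CCC[C@H](C)[C@@H](O[Si](C)(C)C(C)(C)C)[C@@H]2OC(=O)C(=C)[C@@H]2C[C@H]3O[C@]3(C)CCC1O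
F13 | step 20 | macrocyclic (3R,4R)-epoxy enone | C=C1CCC[C@H](C)[C@@H](O[Si](C)(C)C(C)(C)C)[C@@H]2OC(=O)C(=C)[C@@H]2C[C@H]3O[C@]3(C)CCC1=O
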